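**Retrosynthetic overview**
1. Target 28 ⇐ double O‑acetylation of diol lactone 25.
2. 25 ⇐ key step: intramolecular CrCl2 Barbier allylation of bromo‑enoate aldehyde 22. The C7–C8 bond comes from an allylchromium (homoenolate, d3 equivalent) whose acrylate β‑carbon attacks the aldehyde carbon; this closes the ten‑membered carbocycle, sets C7/C8 and lactonises in the same pot.
3. 22 ⇐ cross‑metathesis of vinyl carbinol 19 with methyl 2‑(bromomethyl)acrylate; 19 ⇐ Felkin vinyl‑Grignard addition (C6) to epoxy lactol 15.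
4. 15 ⇐ temporary δ‑lactone 12 (RCM), which locks the Z C4=C5 alkene and relays C2 to the oxirane; 12 ⇐ Ir‑catalysed methallylation (C2) of allylic alcohol 6 ⇐ carboalumination of alkyne 1 (E C1=C10).
5. Ring order: temporary δ‑lactone (step 4) → oxirane (step 5) → δ‑lactone opened (steps 6–7) → ten‑membered carbocycle and α‑methylene‑γ‑lactone together (step 11).

Assumption: the target is taken exactly as the given SMILES, i.e. 2S,4R,5S,6S,7R,8R with a cis‑fused 12,8‑lactone, a cis 4,5‑oxirane and an E‑1(10) alkene; labels C1–C15 are germacrane positions of the target and are used for all intermediates.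

**Step 1**
Reactants: 1 tert‑butyl(but‑3‑yn‑1‑yloxy)dimethylsilane; 2 trimethylaluminium; 3 paraformaldehyde
Product: 6 (2E)‑5‑{[tert‑butyl(dimethyl)silyl]oxy}‑3‑methylpent‑2‑en‑1‑ol, via alkenylalane 4 (not isolated), via lithium alanate 5 (not isolated)
Conditions: Me3Al (2.5 equiv), Cp2ZrCl2 (0.25 equiv), CH2Cl2, 0 °C to rt; then n‑BuLi, THF, −78 °C; (CH2O)n, rt; aq. potassium sodium tartrate
Reagents that add atoms: trimethylaluminium 2, C[Al](C)C; paraformaldehyde 3, C=O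
Why: Negishi zirconium‑catalysed carboalumination adds methyl and aluminium syn across the terminal alkyne, fixing the E trisubstituted C1=C10 alkene, and the derived alanate is hydroxymethylated with retention of geometry.

**Step 2**
Reactants: 6 (2E)‑5‑{[tert‑butyl(dimethyl)silyl]oxy}‑3‑methylpent‑2‑en‑1‑ol; 7 3‑chloro‑2‑methylprop‑1‑ene
Product: 9 (4S,5E)‑8‑{[tert‑butyl(dimethyl)silyl]oxy}‑2,6‑dimethylocta‑1,5‑dien‑4‑ol, via enal 8 (not isolated)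
Conditions: [Ir(cod)Cl]2 (2.5 mol%), (S)‑SEGPHOS (5 mol%), 4‑chloro‑3‑nitrobenzoic acid (10 mol%), Cs2CO3 (1.2 equiv), THF, 100 °C
Reagents that add atoms: 3‑chloro‑2‑methylprop‑1‑ene 7, C=C(C)CCl
Why: Krische iridium‑catalysed transfer‑hydrogenative carbonyl methallylation: the catalyst dehydrogenates the allylic alcohol to enal 8 and the chiral π‑methallyliridium adds to one enantioface through a closed transition state, setting C2 of the target as S under catalyst control (the ligand antipode gives the 4R alcohol; the sense is to be confirmed by Mosher analysis).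

**Step 3**
Reactants: 9 (4S,5E)‑8‑{[tert‑butyl(dimethyl)silyl]oxy}‑2,6‑dimethylocta‑1,5‑dien‑4‑ol; 10 prop‑2‑enoyl chloride
Product: 11 (4S,5E)‑8‑{[tert‑butyl(dimethyl)silyl]oxy}‑2,6‑dimethylocta‑1,5‑dien‑4‑yl prop‑2‑enoate
Conditions: Et3N, DMAP (cat.), CH2Cl2, 0 °C
Reagents that add atoms: prop‑2‑enoyl chloride 10, C=CC(=O)Cl
Why: DMAP‑catalysed O‑acylation of the secondary alcohol; no stereocentre is touched.

**Step 4**
Reactants: 11 (4S,5E)‑8‑{[tert‑butyl(dimethyl)silyl]oxy}‑2,6‑dimethylocta‑1,5‑dien‑4‑yl prop‑2‑enoate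
Product: 12 (6S)‑6‑[(1E)‑4‑{[tert‑butyl(dimethyl)silyl]oxy}‑2‑methylbut‑1‑en‑1‑yl]‑4‑methyl‑5,6‑dihydro‑2H‑pyran‑2‑one
Conditions: second‑generation Grubbs catalyst (5 mol%), CH2Cl2 (5 mM), 40 °C
Reagents that add atoms: none
Why: Ring‑closing metathesis of the acrylate onto the 1,1‑disubstituted alkene closes the six‑membered unsaturated lactone, which locks the C4=C5 alkene in the Z geometry; the trisubstituted C1=C10 alkene does not react.

**Step 5**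
Reactants: 12 (6S)‑6‑[(1E)‑4‑{[tert‑butyl(dimethyl)silyl]oxy}‑2‑methylbut‑1‑en‑1‑yl]‑4‑methyl‑5,6‑dihydro‑2H‑pyran‑2‑one; 13 tert‑butyl hydroperoxide
Product: 14 (1R,4S,6R)‑4‑[(1E)‑4‑{[tert‑butyl(dimethyl)silyl]oxy}‑2‑methylbut‑1‑en‑1‑yl]‑6‑methyl‑3,7‑dioxabicyclo[4.1.0]heptan‑2‑one
Conditions: t‑BuOOH, n‑BuLi, THF, −78 to −20 °C
Reagents that add atoms: tert‑butyl hydroperoxide 13, CC(C)(C)OO
Why: Weitz–Scheffer‑type nucleophilic epoxidation: lithium tert‑butyl peroxide adds to C4 axially on the half‑chair, anti to the pseudo‑equatorial side chain, and the enolate closes the oxirane trans to that side chain, which is the C4/C5 configuration of the target; the electron‑rich C1=C10 alkene is untouched.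

**Step 6**
Reactants: 14 (1R,4S,6R)‑4‑[(1E)‑4‑{[tert‑butyl(dimethyl)silyl]oxy}‑2‑methylbut‑1‑en‑1‑yl]‑6‑methyl‑3,7‑dioxabicyclo[4.1.0]heptan‑2‑one
Product: 15 (1R,4S,6R)‑4‑[(1E)‑4‑{[tert‑butyl(dimethyl)silyl]oxy}‑2‑methylbut‑1‑en‑1‑yl]‑6‑methyl‑3,7‑dioxabicyclo[4.1.0]heptan‑2‑ol (anomer mixture)
Conditions: i‑Bu2AlH (1.1 equiv), CH2Cl2, −78 °C; aq. potassium sodium tartrate
Reagents that add atoms: none
Why: Partial reduction of the lactone to the lactol, the tetrahedral aluminate being stable at −78 °C; oxirane and silyl ether survive.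

**Step 7**
Reactants: 15 epoxy lactol (name as above); 16 vinylmagnesium bromide
Product: 18 (1S)‑1‑{(2S,3R)‑3‑[(2S,3E)‑6‑{[tert‑butyl(dimethyl)silyl]oxy}‑2‑hydroxy‑4‑methylhex‑3‑en‑1‑yl]‑3‑methyloxiran‑2‑yl}prop‑2‑en‑1‑ol, via hydroxy aldehyde 17 (not isolated)
Conditions: CH2=CHMgBr (4 equiv), THF, −78 to −20 °C; aq. NH4Cl
Reagents that add atoms: vinylmagnesium bromide 16, C=C[Mg]Br
Why: Grignard 1,2‑addition to the aldehyde released from the magnesium lactolate; Felkin–Anh (Cornforth) attack anti to the oxirane C–O bond of the cis‑substituted epoxy aldehyde gives the anti epoxy alcohol, setting C6 as S.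

**Step 8**
Reactants: 18 silyl‑protected vinyl carbinol diol (name as above)
Product: 19 (3E,5S)‑6‑{(2R,3S)‑3‑[(1S)‑1‑hydroxyprop‑2‑en‑1‑yl]‑2‑methyloxiran‑2‑yl}‑3‑methylhex‑3‑ene‑1,5‑diol
Conditions: Bu4NF, AcOH, THF, 0 °C to rt
Reagents that add atoms: none
Why: Fluoride‑induced desilylation, buffered with acetic acid so that the epoxy alcohol does not undergo Payne rearrangement.

**Step 9**
Reactants: 19 triol (name as above); 20 methyl 2‑(bromomethyl)prop‑2‑enoate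
Product: 21 methyl (2Z,4S)‑2‑(bromomethyl)‑4‑{(2S,3R)‑3‑[(2S,3E)‑2,6‑dihydroxy‑4‑methylhex‑3‑en‑1‑yl]‑3‑methyloxiran‑2‑yl}‑4‑hydroxybut‑2‑enoate
Conditions: second‑generation Hoveyda–Grubbs catalyst (10 mol%), 20 (5 equiv), 1,4‑benzoquinone (10 mol%), CH2Cl2, 40 °C; product used at once
Reagents that add atoms: methyl 2‑(bromomethyl)prop‑2‑enoate 20, C=C(CBr)C(=O)OC
Why: Olefin cross‑metathesis of the monosubstituted alkene with the 1,1‑disubstituted acrylate gives the thermodynamic trisubstituted enoate with C6 trans to the ester (the Z bromide); the phosphine‑free catalyst spares the allylic bromide and the trisubstituted alkene stays inert.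

**Step 10**
Reactants: 21 bromo‑enoate triol (name as above)
Product: 22 methyl (2Z,4S)‑2‑(bromomethyl)‑4‑hydroxy‑4‑{(2S,3R)‑3‑[(2S,3E)‑2‑hydroxy‑4‑methyl‑6‑oxohex‑3‑en‑1‑yl]‑3‑methyloxiran‑2‑yl}but‑2‑enoate
Conditions: TEMPO (10 mol%), PhI(OAc)2 (1.1 equiv), CH2Cl2, 0 °C; used crude
Reagents that add atoms: none
Why: TEMPO/PhI(OAc)2 oxidation takes the primary alcohol to the aldehyde much faster than it touches the two secondary alcohols, and the neutral conditions keep the β,γ‑unsaturated aldehyde out of conjugation.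

**Step 11 (key step)**
Reactants: 22 bromo‑enoate aldehyde (name as above)
Product: 25 (2S,4R,5S,6S,7S,8R)‑4,5‑epoxy‑2,6‑dihydroxygermacra‑1(10)E,11(13)‑dien‑12,8‑olide, via allylchromium species 23 (not isolated), via hydroxy ester 24 (not isolated)
Conditions: CrCl2 (8 equiv), THF, rt, slow addition of 22 (final 2 mM); aq. NH4Cl
Reagents that add atoms: none
Why: Intramolecular Nozaki–Hiyama‑type Barbier allylation: divalent chromium turns the allylic bromide into allylchromium 23, a homoenolate (d3) equivalent whose normally electrophilic acrylate β‑carbon C7 attacks the aldehyde carbon C8 through a six‑membered chair transition state; the Z reagent with C9 equatorial gives the 7,8‑syn adduct 24, which lactonises to the cis lactone, and because H6 must face the incoming aldehyde (avoiding C5/C9 syn‑pentane strain) while the C6 hydroxyl sits inside, coordinated to chromium, addition occurs anti to the C5 tether and gives the target configuration at C7 and C8 (the S label at C7 in 25 arises only from CIP priorities).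

**Step 12**
Reactants: 25 diol lactone (name as above); 26 acetic anhydride
Product: 28 (2S,4R,5S,6S,7R,8R)‑2,6‑diacetoxy‑4,5‑epoxygermacra‑1(10)E,11(13)‑dien‑12,8‑olide (CNP0270851.1), via monoacetate 27 (not isolated)
Conditions: Ac2O, pyridine, DMAP (cat.), CH2Cl2, 0 °C
Reagents that add atoms: acetic anhydride 26, CC(=O)OC(C)=O
Why: DMAP‑catalysed O‑acetylation of both secondary alcohols with retention; it is run cold and directly after step 11 so that the C6 hydroxyl is capped before it can translactonise.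

**Compound list**
1 | tert‑butyl(but‑3‑yn‑1‑yloxy)dimethylsilane | C#CCCO[Si](C)(C)C(C)(C)C | starting material
2 | trimethylaluminium | C[Al](C)C | starting material
3 | paraformaldehyde (monomer shown) | C=O | starting material
4 | [(1E)‑4‑{[tert‑butyl(dimethyl)silyl]oxy}‑2‑methylbut‑1‑en‑1‑yl]dimethylalane | CC(C)(C)[Si](C)(C)OCC/C(C)=C/[Al](C)C | intermediate
5 | lithium butyl[(1E)‑4‑{[tert‑butyl(dimethyl)silyl]oxy}‑2‑methylbut‑1‑en‑1‑yl]dimethylalanate | [Li+].CC(C)(C)[Si](C)(C)OCC/C(C)=C/[Al-](C)(C)CCCC | intermediate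
6 | (2E)‑5‑{[tert‑butyl(dimethyl)silyl]oxy}‑3‑methylpent‑2‑en‑1‑ol | CC(C)(C)[Si](C)(C)OCC/C(C)=C/CO | intermediate
7 | 3‑chloro‑2‑methylprop‑1‑ene | C=C(C)CCl | starting material
8 | (2E)‑5‑{[tert‑butyl(dimethyl)silyl]oxy}‑3‑methylpent‑2‑enal | CC(C)(C)[Si](C)(C)OCC/C(C)=C/C=O | intermediate
9 | (4S,5E)‑8‑{[tert‑butyl(dimethyl)silyl]oxy}‑2,6‑dimethylocta‑1,5‑dien‑4‑ol | CC(C)(C)[Si](C)(C)OCC/C(C)=C/[C@@H](O)CC(C)=C | intermediate
10 | prop‑2‑enoyl chloride | C=CC(=O)Cl | starting material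
11 | (4S,5E)‑8‑{[tert‑butyl(dimethyl)silyl]oxy}‑2,6‑dimethylocta‑1,5‑dien‑4‑yl prop‑2‑enoate | CC(C)(C)[Si](C)(C)OCC/C(C)=C/[C@@H](OC(=O)C=C)CC(C)=C | intermediate
12 | (6S)‑6‑[(1E)‑4‑{[tert‑butyl(dimethyl)silyl]oxy}‑2‑methylbut‑1‑en‑1‑yl]‑4‑methyl‑5,6‑dihydro‑2H‑pyran‑2‑one | CC(C)(C)[Si](C)(C)OCC/C(C)=C/[C@@H]1CC(C)=CC(=O)O1 | intermediate
13 | tert‑butyl hydroperoxide | CC(C)(C)OO | starting material
14 | (1R,4S,6R)‑4‑[(1E)‑4‑{[tert‑butyl(dimethyl)silyl]oxy}‑2‑methylbut‑1‑en‑1‑yl]‑6‑methyl‑3,7‑dioxabicyclo[4.1.0]heptan‑2‑one (oxirane trans to the side chain) | CC(C)(C)[Si](C)(C)OCC/C(C)=C/[C@@H]1C[C@@]2(C)O[C@H]2C(=O)O1 | intermediate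
15 | (1R,4S,6R)‑4‑[(1E)‑4‑{[tert‑butyl(dimethyl)silyl]oxy}‑2‑methylbut‑1‑en‑1‑yl]‑6‑methyl‑3,7‑dioxabicyclo[4.1.0]heptan‑2‑ol (anomer mixture) | CC(C)(C)[Si](C)(C)OCC/C(C)=C/[C@@H]1C[C@@]2(C)O[C@H]2C(O)O1 | intermediate
16 | vinylmagnesium bromide | C=C[Mg]Br | starting material
17 | (2R,3R)‑3‑[(2S,3E)‑6‑{[tert‑butyl(dimethyl)silyl]oxy}‑2‑hydroxy‑4‑methylhex‑3‑en‑1‑yl]‑3‑methyloxirane‑2‑carbaldehyde (open form of 15, present as its magnesium alkoxide) | CC(C)(C)[Si](C)(C)OCC/C(C)=C/[C@@H](O)C[C@@]1(C)O[C@H]1C=O | intermediate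
18 | (1S)‑1‑{(2S,3R)‑3‑[(2S,3E)‑6‑{[tert‑butyl(dimethyl)silyl]oxy}‑2‑hydroxy‑4‑methylhex‑3‑en‑1‑yl]‑3‑methyloxiran‑2‑yl}prop‑2‑en‑1‑ol | CC(C)(C)[Si](C)(C)OCC/C(C)=C/[C@@H](O)C[C@@]1(C)O[C@H]1[C@@H](O)C=C | intermediate
19 | (3E,5S)‑6‑{(2R,3S)‑3‑[(1S)‑1‑hydroxyprop‑2‑en‑1‑yl]‑2‑methyloxiran‑2‑yl}‑3‑methylhex‑3‑ene‑1,5‑diol | OCC/C(C)=C/[C@@H](O)C[C@@]1(C)O[C@H]1[C@@H](O)C=C | intermediate
20 | methyl 2‑(bromomethyl)prop‑2‑enoate | C=C(CBr)C(=O)OC | starting material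
21 | methyl (2Z,4S)‑2‑(bromomethyl)‑4‑{(2S,3R)‑3‑[(2S,3E)‑2,6‑dihydroxy‑4‑methylhex‑3‑en‑1‑yl]‑3‑methyloxiran‑2‑yl}‑4‑hydroxybut‑2‑enoate | OCC/C(C)=C/[C@@H](O)C[C@@]1(C)O[C@H]1[C@@H](O)/C=C(\CBr)C(=O)OC | intermediate
22 | methyl (2Z,4S)‑2‑(bromomethyl)‑4‑hydroxy‑4‑{(2S,3R)‑3‑[(2S,3E)‑2‑hydroxy‑4‑methyl‑6‑oxohex‑3‑en‑1‑yl]‑3‑methyloxiran‑2‑yl}but‑2‑enoate | O=CC/C(C)=C/[C@@H](O)C[C@@]1(C)O[C@H]1[C@@H](O)/C=C(\CBr)C(=O)OC | intermediate
23 | allylchromium dichloride derived from 22 (C13–CrCl2 in place of C13–Br) | O=CC/C(C)=C/[C@@H](O)C[C@@]1(C)O[C@H]1[C@@H](O)/C=C(\C[Cr](Cl)Cl)C(=O)OC | intermediate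
24 | methyl (2S,4R,5S,6S,7R,8R)‑4,5‑epoxy‑2,6,8‑trihydroxygermacra‑1(10)E,11(13)‑dien‑12‑oate (formed as its chromium alkoxide) | O[C@@H]1C/C(C)=C/[C@@H](O)C[C@@]2(C)O[C@H]2[C@@H](O)[C@@H]1C(=C)C(=O)OC | intermediate
25 | (2S,4R,5S,6S,7S,8R)‑4,5‑epoxy‑2,6‑dihydroxygermacra‑1(10)E,11(13)‑dien‑12,8‑olide | C=C1C(=O)O[C@@H]2C/C(C)=C/[C@@H](O)C[C@@]3(C)O[C@H]3[C@@H](O)[C@H]12 | intermediate
26 | acetic anhydride | CC(=O)OC(C)=O | starting material
27 | (2S,4R,5S,6S,7S,8R)‑2‑acetoxy‑4,5‑epoxy‑6‑hydroxygermacra‑1(10)E,11(13)‑dien‑12,8‑olide | C=C1C(=O)O[C@@H]2C/C(C)=C/[C@@H](OC(C)=O)C[C@@]3(C)O[C@H]3[C@@H](O)[C@H]12 | intermediate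
28 | (2S,4R,5S,6S,7R,8R)‑2,6‑diacetoxy‑4,5‑epoxygermacra‑1(10)E,11(13)‑dien‑12,8‑olide (CNP0270851.1) | C=C1C(=O)O[C@@H]2C/C(C)=C/[C@@H](OC(C)=O)C[C@@]3(C)O[C@H]3[C@@H](OC(C)=O)[C@H]12 | target

**Totals**
Total step count: 12. Longest linear sequence: 12 (the route is fully linear from 1).

**Three steps most likely to fail**

Step 11, the macrocyclisation, is the largest risk. The allylchromium can be protonated by the free hydroxyls or oligomerise, the C7 face selectivity depends on the C6 hydroxyl taking the inside position, and the free C6 hydroxyl could translactonise to the 12,6‑olide. The fallback sets out from diol 18 and comes back at target 28. Ac2O/pyridine/DMAP converts 18 into the bis‑acetate F1. Cross‑metathesis of F1 with 20 (second‑generation Hoveyda–Grubbs catalyst) gives the bromo‑enoate F2. HF·pyridine removes the silyl ether to give the primary alcohol F3, and TEMPO/PhI(OAc)2 gives the aldehyde F4. CrCl2 in THF at high dilution then closes carbocycle and lactone to give 28 directly. No free hydroxyl is left to quench the organometallic or to translactonise, the acetoxy group (smaller than the C5 branch) still takes the inside position, and the final acetylation is no longer needed.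

Step 9, the cross‑metathesis, joins a hindered allylic alcohol with a 1,1‑disubstituted acrylate and may stall; bromide 21 can also close to a 2,5‑dihydrofuran by internal O‑alkylation. The fallback sets out from lactol 15 and comes back at 21. The lithium acetylide of tert‑butyldimethyl(prop‑2‑yn‑1‑yloxy)silane adds to 15 to give the propargylic diol F5. Syn‑hydrozirconation with Cp2Zr(H)Cl (zirconium at the less hindered alkyne carbon) and iodinolysis give the vinyl iodide F6. PdCl2(PPh3)2‑catalysed methoxycarbonylation (CO, MeOH, Et3N) gives the silyloxymethyl enoate F7 with the ester trans to C6. Bu4NF removes both silyl ethers to give the tetraol F8, and NBS/Me2S brominates only the allylic primary alcohol to return 21.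

Step 5, the nucleophilic epoxidation, may be slow on the β,β‑disubstituted lactone and its trans selectivity is not guaranteed. The fallback sets out from lactone 12 and comes back at epoxy lactone 14. LiAlH4 reduces 12 to the Z‑allylic diol F9. Sharpless asymmetric epoxidation (Ti(OiPr)4, L‑(+)‑diisopropyl tartrate, t‑BuOOH, 4 Å sieves, −20 °C) gives the epoxy diol F10 under reagent control; the secondary allylic alcohol at C2, with its cis alkene substituent, reacts only slowly. TEMPO/PhI(OAc)2 oxidative lactonisation of the 1,5‑diol then returns 14.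

**Further compounds**
F1 | step 11 | (1S)‑1‑{(2S,3R)‑3‑[(2S,3E)‑2‑acetoxy‑6‑{[tert‑butyl(dimethyl)silyl]oxy}‑4‑methylhex‑3‑en‑1‑yl]‑3‑methyloxiran‑2‑yl}prop‑2‑en‑1‑yl acetate | CC(C)(C)[Si](C)(C)OCC/C(C)=C/[C@@H](OC(C)=O)C[C@@]1(C)O[C@H]1[C@@H](OC(C)=O)C=C
F2 | step 11 | methyl (2Z,4S)‑4‑acetoxy‑4‑{(2S,3R)‑3‑[(2S,3E)‑2‑acetoxy‑6‑{[tert‑butyl(dimethyl)silyl]oxy}‑4‑methylhex‑3‑en‑1‑yl]‑3‑methyloxiran‑2‑yl}‑2‑(bromomethyl)but‑2‑enoate | CC(C)(C)[Si](C)(C)OCC/C(C)=C/[C@@H](OC(C)=O)C[C@@]1(C)O[C@H]1[C@@H](OC(C)=O)/C=C(\CBr)C(=O)OC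
F3 | step 11 | methyl (2Z,4S)‑4‑acetoxy‑4‑{(2S,3R)‑3‑[(2S,3E)‑2‑acetoxy‑6‑hydroxy‑4‑methylhex‑3‑en‑1‑yl]‑3‑methyloxiran‑2‑yl}‑2‑(bromomethyl)but‑2‑enoate | OCC/C(C)=C/[C@@H](OC(C)=O)C[C@@]1(C)O[C@H]1[C@@H](OC(C)=O)/C=C(\CBr)C(=O)OC
F4 | step 11 | methyl (2Z,4S)‑4‑acetoxy‑4‑{(2S,3R)‑3‑[(2S,3E)‑2‑acetoxy‑4‑methyl‑6‑oxohex‑3‑en‑1‑yl]‑3‑methyloxiran‑2‑yl}‑2‑(bromomethyl)but‑2‑enoate | O=CC/C(C)=C/[C@@H](OC(C)=O)C[C@@]1(C)O[C@H]1[C@@H](OC(C)=O)/C=C(\CBr)C(=O)OC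
F5 | step 9 | (1S)‑4‑{[tert‑butyl(dimethyl)silyl]oxy}‑1‑{(2S,3R)‑3‑[(2S,3E)‑6‑{[tert‑butyl(dimethyl)silyl]oxy}‑2‑hydroxy‑4‑methylhex‑3‑en‑1‑yl]‑3‑methyloxiran‑2‑yl}but‑2‑yn‑1‑ol | CC(C)(C)[Si](C)(C)OCC/C(C)=C/[C@@H](O)C[C@@]1(C)O[C@H]1[C@@H](O)C#CCO[Si](C)(C)C(C)(C)C
F6 | step 9 | (1S,2E)‑4‑{[tert‑butyl(dimethyl)silyl]oxy}‑1‑{(2S,3R)‑3‑[(2S,3E)‑6‑{[tert‑butyl(dimethyl)silyl]oxy}‑2‑hydroxy‑4‑methylhex‑3‑en‑1‑yl]‑3‑methyloxiran‑2‑yl}‑3‑iodobut‑2‑en‑1‑ol | CC(C)(C)[Si](C)(C)OCC/C(C)=C/[C@@H](O)C[C@@]1(C)O[C@H]1[C@@H](O)/C=C(/I)CO[Si](C)(C)C(C)(C)C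
F7 | step 9 | methyl (2E,4S)‑2‑({[tert‑butyl(dimethyl)silyl]oxy}methyl)‑4‑{(2S,3R)‑3‑[(2S,3E)‑6‑{[tert‑butyl(dimethyl)silyl]oxy}‑2‑hydroxy‑4‑methylhex‑3‑en‑1‑yl]‑3‑methyloxiran‑2‑yl}‑4‑hydroxybut‑2‑enoate | CC(C)(C)[Si](C)(C)OCC/C(C)=C/[C@@H](O)C[C@@]1(C)O[C@H]1[C@@H](O)/C=C(\CO[Si](C)(C)C(C)(C)C)C(=O)OC
F8 | step 9 | methyl (2E,4S)‑4‑{(2S,3R)‑3‑[(2S,3E)‑2,6‑dihydroxy‑4‑methylhex‑3‑en‑1‑yl]‑3‑methyloxiran‑2‑yl}‑4‑hydroxy‑2‑(hydroxymethyl)but‑2‑enoate | OCC/C(C)=C/[C@@H](O)C[C@@]1(C)O[C@H]1[C@@H](O)/C=C(\CO)C(=O)OC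
F9 | step 5 | (2Z,5S,6E)‑9‑{[tert‑butyl(dimethyl)silyl]oxy}‑3,7‑dimethylnona‑2,6‑diene‑1,5‑diol | CC(C)(C)[Si](C)(C)OCC/C(C)=C/[C@@H](O)C/C(C)=C\CO
F10 | step 5 | {(2S,3R)‑3‑[(2S,3E)‑6‑{[tert‑butyl(dimethyl)silyl]oxy}‑2‑hydroxy‑4‑methylhex‑3‑en‑1‑yl]‑3‑methyloxiran‑2‑yl}methanol | CC(C)(C)[Si](C)(C)OCC/C(C)=C/[C@@H](O)C[C@@]1(C)O[C@H]1CO
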